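The ratio of partner charged to substrate charged is the first thing an examiner should ask about this flask.

| setting | zeta | eta | delta | flask |
|---|---|---|---|---|
| substrate | 0.40 M | 0.40 M | 0.80 M | 0.40 M |
| partner | 0.10 M | 0.15 M | 0.20 M | 0.200 M |
| remark | run made earlier | run made earlier | run made earlier |  |
| time |  |  |  | 15 d |

| run | time / d | target / % | substrate / % |
|---|---|---|---|
| zeta | 2.50 | 0 | 100.6 |
| zeta | 4.00 | 1.4 | 98.3 |
| zeta | 8.00 | 5.4 | 94.6 |
| zeta | 12.0 | 15.7 | 82.4 |
| eta | 2.50 | 1.5 | 98.9 |
| eta | 4.00 | 3.2 | 99.3 |
| eta | 8.00 | 21.4 | 77.2 |
| eta | 12.0 | 31.9 | 65.4 |
| delta | 2.50 | 8.4 | 92.6 |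
| delta | 4.00 | 22.9 | 76.8 |
| delta | 8.00 | 21.8 | 75.6 |
| delta | 12.0 | 19.4 | 74.6 |

(scatter of a reading: 0.5 percentage points)

- what was read earlier has a scatter of 0.5 percentage points, one standard deviation

* the moment within 15 d at which there is most target
* the amount of target, in percent of the substrate charged, at that time

Why that ratio? In the early readings, substrate lost reappears as target, one for one. In the delta run, substrate stops near 74.6 %, and the highest target reading is 22.9 %, while partner over substrate there is 25.0 %. So I read partner as the limiting reagent and define the partner ceiling, partner charged over substrate charged, as a fraction of the substrate: 50.0 % for this flask.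

Then will the flask reach its ceiling? That is the weak spot. Late in the delta run, target falls from 21.8 % to 19.4 % between 8.00 d and 12.0 d, while substrate barely moves. As a reading, with its scatter, that is a loss of 0.0292 /d.

How do the two ends join? The early end is a slow start: the eta run stands at 3.2 % at 4.00 d and at 21.4 % at 8.00 d. The late end is the ceiling, eroded by the loss. The rise is S-shaped, so I let target made by the peak have sat for about half the time to the peak.

The forecast puts the peak at 10.5 d with 42 % target, the point where, in its words, “Formation then balances loss”. Taking its time, my own reckoning gives 42.9 %, slightly above its figure, and the half-time is a coarse average.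

The flask gives 42.1 % at 10.4 d.

    partner → decomposition product (k = 7.70 × 10⁻⁵ /h)
    substrate + partner + by-product → target + 2 by-product (k = 0.620 /M²/h)
    substrate + partner → target + by-product (k = 1.86 × 10⁻⁴ /M/h)
    target → over-reaction product (k = 0.00112 /h)

That best stands 7.9 percentage points under the ceiling of 50.0 %, and at that best time the flask holds 5.41 % as over-reaction product. At 5.82 d the flask makes target 17.1 times faster than it uses it up, but at 15.0 d, with partner down to 0.237 % of its own charge, making runs at 0.0682 of the using up and target stands at 38.8 %. A neighbouring flask charged with 1.6 M of substrate, other charges and time held, has a partner ceiling of 12.5 %, and its best is 12.0 %.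

(The runs were computed from invented constants; scatter was added.)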